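The earlier runs and the new flask are simulated on assumed constants.

The theta run climbs from 44% at 15.0 min to 65% at 60.0 min. At 50.0 min the three earlier runs read 60%, 61% and 62%, though c_Q starts at 0.050 M, 0.10 M and 0.20 M. So you may treat the percent curve as independent of charge, take the steps as first order, and read a tank's outlet as the batch curve averaged over exit ages, the residence-time distribution.

| flask | Q | remark | time |
|---|---|---|---|
| theta | 0.10 M | run made earlier |  |
| epsilon | 0.050 M | run made earlier |  |
| delta | 0.20 M | run made earlier |  |
| dusk | 0.10 M | one stirred flow tank at steady state, fed with the mixture as stated, mean residence time 1.0 h |  |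
| noon | 0.10 M | everything together in a closed stirred flask, run for 1.0 h | 1.0 h |

| run | time / min | Z / % |
|---|---|---|
| theta | 15.0 | 44 |
| theta | 30.0 | 54 |
| theta | 50.0 | 61 |
| theta | 60.0 | 65 |
| epsilon | 4.00 | 16 |
| epsilon | 8.00 | 32 |
| epsilon | 20.0 | 46 |
| epsilon | 50.0 | 60 |
| delta | 4.00 | 15 |
| delta | 8.00 | 26 |
| delta | 20.0 | 52 |
| delta | 50.0 | 62 |

(readings scatter by 1.5 percentage points)

- the stated concentrations are those of everything mixed, before any reaction; amounts are the same in each set-up
- the earlier runs were read with a standard deviation of 1.5 percentage points
- the earlier runs were made in a closed, stirred flask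

1. the set-up with the highest amount of Z at the outlet or at the end, in percent of the Q put in ("none" if the first two lie within 2 percentage points) (dusk / noon / none)
2. amount of Z at the outlet or at the end, in percent of the Q put in, dusk
3. amount of Z at the outlet or at the end, in percent of the Q put in, noon

Turn the question round: for dusk to beat noon, that average must exceed the curve at 1.0 h, which is noon's age and dusk's mean age. Fit a single exponential, P(1 − exp(−t/T)), to theta's readings at 30.0 min and 60.0 min. You get the rise time T = 18.9 min, the time constant of the climb, and the plateau P = 67.8%, both readings with their scatter. Averaging over exponential ages gives Pτ/(τ + T) in closed form, so my dusk is 51.6%. That lies 13 percentage points under theta's last reading, more than the margin of 2 points. The opposite outcome needs a curve that bends upward with age, and theta's bends the other way: it reads 54% by 30.0 min and gains 11 points over the next 30.0 min.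

The forecast gives noon, with dusk 46% and noon 64%: “Noon wins either way.” My dusk stands higher than its.

The flask gives noon: dusk 53.4%, noon 63.7%.

    Q → G (k = 0.130 min⁻¹)
    Q ⇌ D (K = 2.90, k = 0.0260 min⁻¹)
    G → J (k = 0.0910 min⁻¹)
    G → Z (k = 0.320 min⁻¹)
    Q ⇌ L (K = 1.40, k = 0.0950 min⁻¹)

Dusk lies 1.8 points above the rise-time figure. On noon's later reading, the same T gives 67.2% at 1.5 h, and the flask gives 68.0%. In noon, Q → G had half of its turnover up to 1.0 h done by 0.0975 h and G → Z by 0.145 h. From 0.500 h to 1.00 h, Q fell from 4.55% to 1.90%, L from 13.1% to 4.86% and D from 11.6% to 10.9%, while Z rose from 53.9% to 63.7%, and at 10.0 h Z stands at 77.6%, above the plateau.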